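**Retrosynthetic overview**

1. Target ⇐ ligand-controlled 1,4-hydride addition to the C2=C3 bond of the bis-MOM flavone (sets 2S), then acid removal of the MOM groups.
2. Pyranone ring ⇐ carbonylative annulation of an o-iodophenol with phenylacetylene and CO; the phenol oxygen lies para to the piperidine, so only the 6-substituted chromone can form.
3. That phenol oxygen and the iodide ⇐ C–H borylation/oxidation and iodination of a symmetric 2-(2,6-dialkoxyphenyl)-1-methylpiperidine.
4. Piperidine ⇐ asymmetric hydrogenation and N-methylation of a 2-aryl cyclic imine ⇐ arylative Beckmann ring expansion of cyclopentanone oxime mesylate with the ortho-metalated bis-MOM ether of resorcinol.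
5. Ring order: benzene ring (from resorcinol) → piperidine (five-membered carbocycle expanded to the six-membered N-ring) → pyranone ring last.

Assumption: the ligand enantiomers named in steps 4 and 8 are taken to give the (R)-piperidine and the (2S)-flavanone; if a model run shows the opposite sense, the antipodal ligand is used.

**Route**

Step 1
Reactants: 1 resorcinol
Product: 2 1,3-bis(methoxymethoxy)benzene
Conditions: MOMCl (2.5 equiv), i-Pr2NEt (3 equiv), CH2Cl2, 0 °C → rt
Reagents that add atoms: chloromethyl methyl ether (MOMCl), COCCl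
Why: Williamson-type O-alkylation of both phenols gives the bis-acetal, which serves as phenol protection and as the pair of directing groups for ortho-metalation.

Step 2
Reactants: 3 cyclopentanone oxime
Product: 4 cyclopentanone O-(methylsulfonyl)oxime
Conditions: MsCl, Et3N, CH2Cl2, −20 °C (used cold, without storage)
Reagents that add atoms: methanesulfonyl chloride, CS(=O)(=O)Cl
Why: O-sulfonylation turns the oxime N–O bond into a leaving group for the Beckmann step, and the symmetric ketone leaves no E/Z or regiochemical question.

Step 3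
Reactants: 2 1,3-bis(methoxymethoxy)benzene; 4 cyclopentanone O-(methylsulfonyl)oxime
Product: 7 6-[2,6-bis(methoxymethoxy)phenyl]-2,3,4,5-tetrahydropyridine, via aryllithium 5 (not isolated), via arylalane 6 (not isolated)
Conditions: 2 (2.2 equiv), n-BuLi, Et2O, 0 °C → rt; Et2AlCl, −78 → 0 °C; Et2O exchanged for CH2Cl2; 4 (1.0 equiv), −78 → 0 °C; aq. NaF
Reagents that add atoms: none
Why: Proposed new method: directed ortho-metalation puts lithium at C2 between the two MOM ethers and Et2AlCl converts it into the chelated mixed alane 6; its Lewis-acidic aluminium ionises the mesylate of 4 while the anti ring C–C bond shifts from carbon to nitrogen (Beckmann 1,2-shift, cyclopentane → six-membered cyclic nitrilium), and the aluminate then hands its sp2 aryl group (a better bridging group than ethyl) to the nitrilium carbon, so ring expansion and aryl–C2 bond formation occur in one operation; the closest known reaction type is the organoaluminium-promoted Beckmann rearrangement–alkylation of oxime sulfonates with trialkyl- and alkynylalanes, and the new element is transfer of a di-ortho-alkoxy aryl group from an aryl(dialkyl)alane made by ortho-metalation.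

Step 4
Reactants: 7 6-[2,6-bis(methoxymethoxy)phenyl]-2,3,4,5-tetrahydropyridine
Product: 9 (2R)-2-[2,6-bis(methoxymethoxy)phenyl]-1-methylpiperidine, via NH-piperidine 8 (not isolated)
Conditions: [Ir(cod)Cl]2 (1 mol %), (S,S)-f-Binaphane (2.2 mol %), I2 (5 mol %), H2 (50 bar), CH2Cl2, rt; then 37 % aq. HCHO, NaBH(OAc)3, rt
Reagents that add atoms: formaldehyde, C=O
Why: Iridium-catalysed asymmetric hydrogenation of the cyclic 2-aryl imine delivers hydride to one face under control of the chiral ferrocenyl diphosphine and sets the (R) benzylic centre, after which reductive amination with formaldehyde (Abdel-Magid conditions) methylates nitrogen without touching that centre.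

Step 5
Reactants: 9 (2R)-2-[2,6-bis(methoxymethoxy)phenyl]-1-methylpiperidine
Product: 11 3,5-bis(methoxymethoxy)-4-[(2R)-1-methylpiperidin-2-yl]phenol, via arylboronate 10 (not isolated)
Conditions: [Ir(OMe)(cod)]2 (1.5 mol %), 4,4'-di-tert-butyl-2,2'-bipyridine (3 mol %), HBpin (1.5 equiv), THF, 80 °C; then 30 % aq. H2O2, aq. NaOH, 0 °C, 30 min; Na2S2O3
Reagents that add atoms: hydrogen peroxide, OO
Why: Sterically controlled iridium-catalysed C–H borylation goes to the only aromatic C–H without an ortho substituent (para to the piperidine), and boronate oxidation at 0 °C gives the phenol at that carbon faster than the tertiary amine is N-oxidised (one-pot borylation–oxidation).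

Step 6
Reactants: 11 3,5-bis(methoxymethoxy)-4-[(2R)-1-methylpiperidin-2-yl]phenol
Product: 12 2-iodo-3,5-bis(methoxymethoxy)-4-[(2R)-1-methylpiperidin-2-yl]phenol
Conditions: NIS (1.0 equiv), CH2Cl2, −40 → −20 °C
Reagents that add atoms: N-iodosuccinimide, O=C1CCC(=O)N1I
Why: Electrophilic aromatic iodination ortho to the free phenol; the two ortho positions are equivalent by symmetry, so one equivalent of NIS at low temperature gives a single mono-iodide, with the diiodide as the only by-product to control.

Step 7
Reactants: 12 2-iodo-3,5-bis(methoxymethoxy)-4-[(2R)-1-methylpiperidin-2-yl]phenol; 13 phenylacetylene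
Product: 15 5,7-bis(methoxymethoxy)-6-[(2R)-1-methylpiperidin-2-yl]-2-phenyl-4H-chromen-4-one, via ynone 14 (not isolated)
Conditions: PdCl2(PPh3)2 (5 mol %), CO (1 atm), Et2NH, 50 °C (copper-free)
Reagents that add atoms: carbon monoxide, [C-]#[O+]
Why: Copper-free carbonylative Sonogashira coupling gives the o-hydroxyaryl ynone, which closes 6-endo in diethylamine to the flavone (carbonylative annulation of o-iodophenols); because the cyclising oxygen is the one para to the piperidine, only the 6-substituted chromone can form.

Step 8
Reactants: 15 5,7-bis(methoxymethoxy)-6-[(2R)-1-methylpiperidin-2-yl]-2-phenyl-4H-chromen-4-one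
Product: 18 (2S)-5,7-dihydroxy-6-[(2R)-1-methylpiperidin-2-yl]-2-phenyl-2,3-dihydro-4H-chromen-4-one, via silyl enol ether 16 (not isolated), via MOM-protected flavanone 17 (not isolated)
Conditions: Cu(OAc)2 (5 mol %), (S)-DTBM-SEGPHOS (5.5 mol %), (EtO)2MeSiH (3 equiv), toluene, 0 °C → rt; then degassed 3 M HCl in MeOH, 40 °C; NaHCO3 to pH 7–8
Reagents that add atoms: none
Why: Ligand-controlled asymmetric conjugate reduction by copper hydride delivers hydride to C2 of the flavone and sets (2S), the enolate being trapped as the silyl enol ether so that neither ring-opening nor over-reduction occurs; acid methanolysis then frees the ketone and both phenols without base, so neither C2 nor the benzylic amine centre epimerises.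

**Compound list**

1 | resorcinol | Oc1cccc(O)c1 | starting material
2 | 1,3-bis(methoxymethoxy)benzene | COCOc1cccc(OCOC)c1 | intermediate
3 | cyclopentanone oxime | ON=C1CCCC1 | starting material
4 | cyclopentanone O-(methylsulfonyl)oxime | CS(=O)(=O)ON=C1CCCC1 | intermediate
5 | [2,6-bis(methoxymethoxy)phenyl]lithium | [Li]c1c(OCOC)cccc1OCOC | intermediate
6 | [2,6-bis(methoxymethoxy)phenyl]diethylaluminium | CC[Al](CC)c1c(OCOC)cccc1OCOC | intermediate
7 | 6-[2,6-bis(methoxymethoxy)phenyl]-2,3,4,5-tetrahydropyridine | COCOc1cccc(OCOC)c1C1=NCCCC1 | intermediate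
8 | (2R)-2-[2,6-bis(methoxymethoxy)phenyl]piperidine | N1CCCC[C@@H]1c1c(OCOC)cccc1OCOC | intermediate
9 | (2R)-2-[2,6-bis(methoxymethoxy)phenyl]-1-methylpiperidine | CN1CCCC[C@@H]1c1c(OCOC)cccc1OCOC | intermediate
10 | (2R)-2-[2,6-bis(methoxymethoxy)-4-(4,4,5,5-tetramethyl-1,3,2-dioxaborolan-2-yl)phenyl]-1-methylpiperidine | CN1CCCC[C@@H]1c1c(OCOC)cc(B2OC(C)(C)C(C)(C)O2)cc1OCOC | intermediate
11 | 3,5-bis(methoxymethoxy)-4-[(2R)-1-methylpiperidin-2-yl]phenol | CN1CCCC[C@@H]1c1c(OCOC)cc(O)cc1OCOC | intermediate
12 | 2-iodo-3,5-bis(methoxymethoxy)-4-[(2R)-1-methylpiperidin-2-yl]phenol | CN1CCCC[C@@H]1c1c(OCOC)cc(O)c(I)c1OCOC | intermediate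
13 | phenylacetylene | C#Cc1ccccc1 | starting material
14 | 1-{6-hydroxy-2,4-bis(methoxymethoxy)-3-[(2R)-1-methylpiperidin-2-yl]phenyl}-3-phenylprop-2-yn-1-one | CN1CCCC[C@@H]1c1c(OCOC)cc(O)c(C(=O)C#Cc2ccccc2)c1OCOC | intermediate
15 | 5,7-bis(methoxymethoxy)-6-[(2R)-1-methylpiperidin-2-yl]-2-phenyl-4H-chromen-4-one | CN1CCCC[C@@H]1c1c(OCOC)cc2oc(-c3ccccc3)cc(=O)c2c1OCOC | intermediate
16 | (2S)-4-{[diethoxy(methyl)silyl]oxy}-5,7-bis(methoxymethoxy)-6-[(2R)-1-methylpiperidin-2-yl]-2-phenyl-2H-chromene | CN1CCCC[C@@H]1c1c(OCOC)cc2c(c1OCOC)C(O[Si](C)(OCC)OCC)=C[C@@H](c1ccccc1)O2 | intermediate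
17 | (2S)-5,7-bis(methoxymethoxy)-6-[(2R)-1-methylpiperidin-2-yl]-2-phenyl-2,3-dihydro-4H-chromen-4-one | CN1CCCC[C@@H]1c1c(OCOC)cc2c(c1OCOC)C(=O)C[C@@H](c1ccccc1)O2 | intermediate
18 | (2S)-5,7-dihydroxy-6-[(2R)-1-methylpiperidin-2-yl]-2-phenyl-2,3-dihydro-4H-chromen-4-one | CN1CCCC[C@@H]1c1c(O)cc2c(c1O)C(=O)C[C@@H](c1ccccc1)O2 | target

**Step count and risks**

Total steps: 8. Longest linear sequence: 7 (steps 1, 3, 4, 5, 6, 7, 8; step 2 is a one-step branch).

Three steps most likely to fail:

Step 3 (the proposed new step). The mixed alane may transfer ethyl instead of aryl, attack the oxime nitrogen, or be too weakly Lewis acidic in the presence of residual ether. The fallback uses known imine chemistry and sets out from 2. Compound 2 is lithiated as before to the aryllithium 5, which is added at −78 °C → rt to 5-chloropentanenitrile (seven non-hydrogen atoms). Addition to the nitrile gives lithium {1-[2,6-bis(methoxymethoxy)phenyl]-5-chloropentylidene}azanide F1, which closes the ring by intramolecular displacement of chloride. This is the established route from aryl-metal reagents and ω-halonitriles to 2-aryl cyclic imines, and it comes back to the route at 7.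

Step 4. The di-ortho-substituted aryl group twists out of the imine plane and may slow the hydrogenation or erode the ee. The fallback sets out from 7, which is reduced with NaBH4 in MeOH to racemic 2-[2,6-bis(methoxymethoxy)phenyl]piperidine F2. The enantiomers are separated by preparative chromatography on a chiral stationary phase, and the (R)-enantiomer is 8. The route is rejoined at 8, which is N-methylated as in the second half of step 4.

Step 8. The vinylogous-ester enone of a 5-alkoxyflavone is a sluggish acceptor, and a copper enolate that is not silylated quickly could open the pyranone ring to the chalcone and lose the new stereocentre. The fallback sets out from 15 and avoids an enolate altogether. Compound 15 is fully hydrogenated with a chiral ruthenium N-heterocyclic carbene catalyst (Ru(cod)(2-methylallyl)2, chiral imidazolinium salt, KOt-Bu, H2), a known reaction of flavones, to (2S,4S)-5,7-bis(methoxymethoxy)-6-[(2R)-1-methylpiperidin-2-yl]-2-phenyl-3,4-dihydro-2H-chromen-4-ol F3. The benzylic alcohol is then re-oxidised with Dess–Martin periodinane and NaHCO3. This comes back to the route at 17, which is deprotected with HCl in MeOH as in step 8.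

**Further compounds**

F1 | step 3 | lithium {1-[2,6-bis(methoxymethoxy)phenyl]-5-chloropentylidene}azanide | [Li]N=C(CCCCCl)c1c(OCOC)cccc1OCOC
F2 | step 4 | racemic 2-[2,6-bis(methoxymethoxy)phenyl]piperidine | COCOc1cccc(OCOC)c1C1CCCCN1
F3 | step 8 | (2S,4S)-5,7-bis(methoxymethoxy)-6-[(2R)-1-methylpiperidin-2-yl]-2-phenyl-3,4-dihydro-2H-chromen-4-ol | CN1CCCC[C@@H]1c1c(OCOC)cc2c(c1OCOC)[C@@H](O)C[C@@H](c1ccccc1)O2
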